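The quinone is treated as an oxidised 5-alkylresorcinol monomethyl ether, exploiting the 1,3-related oxygens on C2 and C4 (ring numbering: C1 = carbonyl between methoxy-bearing C2 and alkyl-bearing C6; C4 = the other carbonyl). C4, C5 and C6 are the ester, α- and β-carbons of a 2-alkynoate that already carries the (R)-carbinol chain; C1–C2(OMe)–C3 is an acetone enol ether unit. In one operation a Michael–Claisen [3+3] benzannulation joins them: the dilithium dienediolate of (E)-3-methoxybut-2-enoic acid adds to the ynoate (C1–C6) and closes onto its ester carbon (C3–C4); the activating carboxyl group then leaves as CO2. Teuber oxidation installs the C1 oxygen and acetylation completes the target.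

Key step: step 4

Remark on the chemistry: the acetoxy-bearing carbon of the target is (R); it is bought with (R)-epichlorohydrin 1 and is never a reacting centre.

Step 1
Reactants: 1 (R)-epichlorohydrin; 2 dodecylmagnesium bromide
Product: 4 (R)-2-tridecyloxirane, via chlorohydrin 3 (not isolated)
Conditions: CuI (10 mol %), THF, −40 to 0 °C; H2O; then powdered NaOH, Et2O, 23 °C
Reagents that add atoms: none
Why: Copper-catalysed SN2 opening of the epoxide at its unsubstituted carbon by the Grignard reagent, then intramolecular Williamson closure of chlorohydrin 3; the carbinol carbon is not a reacting centre, so (R)-1 should give (R)-4.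

Step 2
Reactants: 4 (R)-2-tridecyloxirane; 5 methyl propiolate
Product: 7 methyl (R)-5-hydroxyoctadec-2-ynoate, via lithium acetylide 6 (not isolated)
Conditions: n-BuLi, THF, −78 °C; BF3·OEt2; then 4, −78 °C
Reagents that add atoms: none
Why: Yamaguchi alkynylation, in which lithium acetylide 6 opens the BF3-activated epoxide by SN2 attack at the terminal carbon, leaving the (R) carbinol centre untouched.

Step 3
Reactants: 8 methyl (E)-3-methoxybut-2-enoate
Product: 9 (E)-3-methoxybut-2-enoic acid
Conditions: LiOH, THF/H2O, 40 °C; then cold 1 M HCl to pH 3
Reagents that add atoms: lithium hydroxide, [Li+].[OH-]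
Why: Saponification of a vinylogous carbonate ester; the conjugated enol ether and its E geometry should survive mild base and a brief cold acidification.

Step 4
Reactants: 7 methyl (R)-5-hydroxyoctadec-2-ynoate; 9 (E)-3-methoxybut-2-enoic acid
Product: 12 3-[(R)-2-hydroxypentadecyl]-5-methoxyphenol, via dienediolate 10 (not isolated), via salicylic acid 11 (not isolated)
Conditions: 9 (2.2 equiv), LiN(i-Pr)2 (4.4 equiv), THF, −78 to 0 °C; add 7, −78 to 40 °C; 2 M HCl; then DMSO, 130 °C
Reagents that add atoms: none
Why: The γ-carbon of dienediolate 10 (the terminus at which β-alkoxy dienolates react) adds to the β-carbon of the ynoate of 7 (Michael addition, new bond C1–C6), proton transfer gives a delocalised trienolate in which the E and Z adducts interconvert, and its carboxylate-bearing α-carbon then attacks the ynoate ester carbonyl (Claisen condensation, new bond C3–C4) with loss of methoxide, after which enolisation gives salicylate 11. The closest known reaction type is the Michael–Claisen [3+3] condensation of acetoacetate carbanions with 2-alkynoates or 2-alkenoates that gives resorcylates and dihydroresorcinols. The benzene ring closes by a 6-exo-trig attack of the dienolate carbon on the ester carbonyl (equivalent to a 6π electrocyclisation of the oxidotriene), and aromatisation makes the closure irreversible. No stereocentre is formed, and the carbinol centre, carried as its lithium alkoxide by one extra equivalent of 10, is not a reacting centre. The step needs ring closure onto the ynoate ester and not onto the acyl carbon of the nucleophile: the carboxylate of 10 cannot accept a carbanion, so only the wanted six-membered ring can form, and the methoxy group is already fixed on C2. Acid 11, a salicylic acid flanked by hydroxy and methoxy groups and remote from the side-chain hydroxyl, should lose CO2 on heating, which removes the activating group without a trace.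

Step 5
Reactants: 12 3-[(R)-2-hydroxypentadecyl]-5-methoxyphenol
Product: 13 2-[(R)-2-hydroxypentadecyl]-6-methoxy-1,4-benzoquinone
Conditions: ON(SO3K)2 (Fremy's salt, 2.5 equiv), KH2PO4, H2O/acetone, 23 °C
Reagents that add atoms: potassium nitrosodisulfonate (Fremy's salt), [K+].[K+].[O]N(S(=O)(=O)[O-])S(=O)(=O)[O-]
Why: Teuber oxidation, in which Fremy's radical abstracts the phenolic hydrogen and a second radical couples at the free para carbon C1 before loss of imidodisulfonate gives the para-quinone, as is usual for 3-methoxy-5-alkylphenols; the secondary alcohol is inert.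

Step 6
Reactants: 13 2-[(R)-2-hydroxypentadecyl]-6-methoxy-1,4-benzoquinone
Product: 14 target
Conditions: Ac2O, pyridine, 4-(dimethylamino)pyridine (cat.), CH2Cl2, 0 °C
Reagents that add atoms: acetic anhydride, CC(=O)OC(C)=O
Why: Nucleophile-catalysed O-acylation of the secondary alcohol (Steglich-type acetylation); no bond to the stereocentre is broken, so the (R) configuration is retained.

Compound list
1 | (R)-epichlorohydrin | ClC[C@H]1CO1 | starting material
2 | dodecylmagnesium bromide | CCCCCCCCCCCC[Mg]Br | starting material
3 | (R)-1-chloropentadecan-2-ol | ClC[C@H](O)CCCCCCCCCCCCC | intermediate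
4 | (R)-2-tridecyloxirane | CCCCCCCCCCCCC[C@@H]1CO1 | intermediate
5 | methyl propiolate | C#CC(=O)OC | starting material
6 | methyl 3-lithiopropiolate | [Li]C#CC(=O)OC | intermediate
7 | methyl (R)-5-hydroxyoctadec-2-ynoate | CCCCCCCCCCCCC[C@@H](O)CC#CC(=O)OC | intermediate
8 | methyl (E)-3-methoxybut-2-enoate | CO/C(C)=C/C(=O)OC | starting material
9 | (E)-3-methoxybut-2-enoic acid | CO/C(C)=C/C(=O)O | intermediate
10 | dilithium 3-methoxybuta-1,3-diene-1,1-diolate | [Li+].[Li+].[O-]C([O-])=CC(OC)=C | intermediate
11 | 2-hydroxy-4-[(R)-2-hydroxypentadecyl]-6-methoxybenzoic acid | CCCCCCCCCCCCC[C@@H](O)Cc1cc(O)c(C(=O)O)c(OC)c1 | intermediate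
12 | 3-[(R)-2-hydroxypentadecyl]-5-methoxyphenol | CCCCCCCCCCCCC[C@@H](O)Cc1cc(O)cc(OC)c1 | intermediate
13 | 2-[(R)-2-hydroxypentadecyl]-6-methoxy-1,4-benzoquinone | CCCCCCCCCCCCC[C@@H](O)CC1=CC(=O)C=C(OC)C1=O | intermediate
14 | 2-[(R)-2-acetoxypentadecyl]-6-methoxy-1,4-benzoquinone | CCCCCCCCCCCCC[C@H](CC1=CC(=O)C=C(OC)C1=O)OC(C)=O | target

Total step count: 6. Longest linear sequence: 5 steps (steps 1, 2, 4, 5, 6); step 3 is a side branch.

Steps most likely to fail

1. Step 4. Proton transfer from the propargylic CH2 of 7 to the strongly basic dienediolate may outrun carbon–carbon bond formation. The polyanionic Michael adduct may also fail to close. First attack through the α-carbon would place the carboxyl group next to the side chain, where lactonisation competes with loss of CO2. The fallback buys the ring and does not build it. It sets out from 4: copper-catalysed opening with commercial 3,5-dimethoxyphenylmagnesium chloride (CuI cat., THF, −30 to 0 °C) should give (R)-1-(3,5-dimethoxyphenyl)pentadecan-2-ol F1. Thiolate demethylation of one of its two equivalent methoxy groups (NaSEt, DMF, 150 °C) should then give the phenol, and the route is rejoined at 12.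

2. Step 6. Conjugate addition of the pyridine bases or of the side-chain alkoxide to the methoxyquinone, or redox decomposition, may erode the quinone during acylation. The fallback acetylates before it oxidises and sets out from 12. Ac2O/pyridine should give the diacetate (R)-1-(3-acetoxy-5-methoxyphenyl)pentadecan-2-yl acetate F2. Pyrrolidine (1.1 equiv, CH2Cl2, 0 °C) should cleave only the aryl acetate to (R)-1-(3-hydroxy-5-methoxyphenyl)pentadecan-2-yl acetate F3. Teuber oxidation of F3 with ON(SO3K)2 under the conditions of step 5 should then give the target directly, so the route is rejoined at 14.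

3. Step 2. The thermally fragile lithiated propiolate may oligomerise before it captures the epoxide, and BF3 may rearrange the epoxide to the aldehyde. The fallback introduces the alkyne and the carboxyl carbon separately and sets out from 4. LiC≡CH·H2NCH2CH2NH2 in DMSO at 23 °C should give (R)-heptadec-1-yn-4-ol F4. Double deprotonation (n-BuLi, 2.2 equiv, THF, −78 °C) and carboxylation with CO2 should give (R)-5-hydroxyoctadec-2-ynoic acid F5. Esterification with Me3SiCHN2 in toluene/MeOH then rejoins the route at 7.

Further compounds
F1 | step 4 | (R)-1-(3,5-dimethoxyphenyl)pentadecan-2-ol | CCCCCCCCCCCCC[C@@H](O)Cc1cc(OC)cc(OC)c1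
F2 | step 6 | (R)-1-(3-acetoxy-5-methoxyphenyl)pentadecan-2-yl acetate | CCCCCCCCCCCCC[C@@H](OC(C)=O)Cc1cc(OC(C)=O)cc(OC)c1
F3 | step 6 | (R)-1-(3-hydroxy-5-methoxyphenyl)pentadecan-2-yl acetate | CCCCCCCCCCCCC[C@@H](OC(C)=O)Cc1cc(O)cc(OC)c1
F4 | step 2 | (R)-heptadec-1-yn-4-ol | CCCCCCCCCCCCC[C@@H](O)CC#C
F5 | step 2 | (R)-5-hydroxyoctadec-2-ynoic acid | CCCCCCCCCCCCC[C@@H](O)CC#CC(=O)O
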